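On average 0.104 M of starting material stands in neither column at the last readings of the green, grey and red runs. Call this the bound pool: starting material that has left but is not target. You can read it as nearly all of the 110 mM of free catalyst, holding starting material.

| flask | starting material | second substrate | reagent | protic impurity | free catalyst | remark |
|---|---|---|---|---|---|---|
| green | 0.63 M | 0.44 M | 0.441 M | 0.189 M | 110 mM | run made earlier |
| grey | 0.63 M | 0.69 M | 0.441 M | 0.189 M | 110 mM | run made earlier |
| red | 0.95 M | 0.315 M | 0.441 M | 0.189 M | 110 mM | run made earlier |
| flask | 0.63 M | 0.315 M | 0.441 M | 0.189 M | 110 mM |  |

| run | time / d | target / % | starting material / % |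
|---|---|---|---|
| green | 4.00 | 57.0 | 25.2 |
| green | 8.00 | 67.4 | 19.4 |
| green | 12.0 | 64.1 | 19.3 |
| green | 15.0 | 64.4 | 17.8 |
| grey | 2.08 | 44.5 | 43.9 |
| grey | 6.00 | 60.6 | 22.9 |
| grey | 10.0 | 64.5 | 21.4 |
| grey | 15.0 | 62.5 | 21.5 |
| red | 2.08 | 34.5 | 58.1 |
| red | 6.00 | 45.6 | 43.7 |
| red | 10.0 | 44.5 | 43.4 |
| red | 15.0 | 45.8 | 43.9 |

(each reading ± 1 percentage point)

- what is bound to the catalyst counts as converted
- no earlier run changes the charge of free catalyst; that part of a forecast is a guess

1. apparent order in second substrate when 30 % of the starting material are converted (percent change of the rate of making target for one percent more second substrate charged)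
2. apparent order in free catalyst when 30 % of the starting material are converted (percent change of the rate of making target for one percent more free catalyst charged)
3. factor on the rate of making target when 30 % of the starting material are converted if free catalyst is charged twice over

Now draw the target curve of the flask. I take the pool to fill first, so target starts behind the loss of starting material. At 30 % conversion, 0.189 M is lost, so target stands near 0.0854 M, and at one reagent per target, 0.356 M of reagent remains. Target in the red run, which has the flask's second substrate charge, reads flat from 6.00 d on, at a mean of 0.430 M. That is just below the reagent charge, so reagent is the limiting reagent. For the flask this level is 68.3 % target.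

The zero of the scale is order one: rate goes with pool times reagent left, and the pool goes with the catalyst. But a larger pool also means less target made at the same conversion, so more reagent is left. This adds pool over reagent left, 0.291, and my order in catalyst is 1.29. On doubling, twice the pool exceeds the loss, so I cap the pool at that loss, which gives a factor of 2.26. The pool reads alike within scatter across the second substrate charges of the green, grey and red runs, so I put that order near zero.

The forecast gives 0.15 for the order in second substrate, 0.9 for the order in free catalyst, which is below mine, and 1.85 for the factor, reasoning “the order in second substrate is small and the order in catalyst near one”.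

    second substrate + protic impurity → quenched substrate (k = 0.00191 L mol⁻¹ min⁻¹)
    second substrate + free catalyst ⇌ catalyst intermediate B (K = 2.02 L mol⁻¹, k = 0.00656 L mol⁻¹ min⁻¹)
    starting material + free catalyst ⇌ catalyst intermediate A (K = 110 L mol⁻¹, k = 0.0191 L mol⁻¹ min⁻¹)
    reagent + catalyst intermediate A → free catalyst + target (k = 0.00468 L mol⁻¹ min⁻¹)
    reagent + catalyst intermediate B → free catalyst + second product (k = 0.00346 L mol⁻¹ min⁻¹)

The flask gives an order of −0.099 in second substrate, an order of 1.2 in free catalyst and a factor of 2.08. It reaches 30 % conversion after 0.531 d, making target at 0.189 M d⁻¹ there. Catalyst intermediate A is the resting state of the flask: at 20.0 d it holds 90.9 % of the catalyst charged, which is 0.100 M, against the pool of 0.104 M read from the green, grey and red runs.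

The runs were generated by integration for an exercise, noise included.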